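**Plan**

- The target is an achiral chain of seven oxygenated benzene rings joined by six ether oxygens, lettered A (2,4,6-trihydroxyphenyl end) to G (3,4,5-trihydroxyphenyl end). In each ring, carbon 1 is the ether carbon on the side of ring A (in ring A, its only ether carbon). There is no stereocentre to set.
- Retrosynthesis: all seventeen O–H go back to O–Me, then the ether between carbon 6 of ring D and carbon 1 of ring E is cut (copper-mediated O-arylation) into an ABCD phenol and an EFG bromide.
- In ABCD, carbon 1 of ring A, carbon 4 of ring B and carbon 4 of ring C are ether carbons that each lie between two oxygenated carbons (carbons 2 and 6 of ring A, 3 and 5 of ring B, 3 and 5 of ring C). Those six C–O bonds are traced back to C–Br, and the hexabromide is cut at its three diaryl ether bonds into the ring D phenol and three units of 3,5-dibromo-4-fluorobenzaldehyde (fluoride SNAr, then formyl-to-hydroxyl Baeyer–Villiger).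
- EFG is cut at its two diaryl ether bonds into 4-bromo-2,6-dimethoxyphenol, whose bromine marks carbon 1 of ring E, and two units of 4-fluoro-2,6-dimethoxybenzaldehyde.
- Forward: ring D phenol, then rings C, B and A one at a time, sixfold bromide-to-methoxide exchange, debenzylation; separately rings E, F, G in that order; union of the two blocks; global demethylation. No ring is formed in any step; all seven come from benzene starting materials.

Key step: step 13

Remark: 4-fluoro-2,6-dimethoxybenzaldehyde and 4-bromo-2,6-dimethoxyphenol are taken as catalogue compounds.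

**Route**

Step 1
Reactants: 1 2,3,4-trimethoxybenzaldehyde
Product: 3 2,3,4-trimethoxyphenol, via aryl formate 2 (not isolated)
Conditions: mCPBA, CH2Cl2, 0 °C to rt; aq. NaHCO3 wash; then K2CO3 (cat.), MeOH, rt
Reagents that add atoms: mCPBA (3-chloroperoxybenzoic acid), OOC(=O)c1cccc(Cl)c1
Why: Baeyer–Villiger oxidation, in which the ortho- and para-methoxy groups make the aryl group migrate in the Criegee adduct in preference to hydride, and the resulting formate is methanolysed.

Step 2
Reactants: 3 2,3,4-trimethoxyphenol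
Product: 4 2-hydroxy-3,4,5-trimethoxybenzaldehyde
Conditions: MgCl2, Et3N, (CH2O)n, MeCN, reflux; aq. HCl work-up
Reagents that add atoms: paraformaldehyde (formaldehyde), C=O
Why: Magnesium-mediated ortho-formylation (Casnati–Skattebøl): the phenoxide bound to magnesium (ArOMgCl) delivers formaldehyde only to the one free ortho carbon, and a second formaldehyde accepts hydride from the benzylic alkoxide to give the aldehyde.

Step 3
Reactants: 4 2-hydroxy-3,4,5-trimethoxybenzaldehyde; 5 benzyl bromide
Product: 6 2-(benzyloxy)-3,4,5-trimethoxybenzaldehyde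
Conditions: K2CO3, DMF, 50 °C
Reagents that add atoms: none
Why: Williamson ether synthesis on the only phenol, which fixes the oxygen that will later bond to ring E as the one non-methyl ether of ring D.

Step 4
Reactants: 6 2-(benzyloxy)-3,4,5-trimethoxybenzaldehyde
Product: 8 2-(benzyloxy)-3,4,5-trimethoxyphenol, via aryl formate 7 (not isolated)
Conditions: mCPBA, CH2Cl2, 0 °C to rt; aq. NaHCO3 wash; then K2CO3 (cat.), MeOH, rt
Reagents that add atoms: mCPBA (3-chloroperoxybenzoic acid), OOC(=O)c1cccc(Cl)c1
Why: Baeyer–Villiger oxidation of a benzaldehyde with ortho-benzyloxy and para-methoxy donors, so aryl migration should dominate and methanolysis of the formate frees the ring D hydroxyl that will bond to ring C while the benzyl ether is untouched.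

Step 5
Reactants: 9 4-fluorobenzaldehyde
Product: 10 3,5-dibromo-4-fluorobenzaldehyde
Conditions: NBS (2.3 equiv), conc. H2SO4, 60 °C
Reagents that add atoms: N-bromosuccinimide, BrN1C(=O)CCC1=O
Why: Electrophilic aromatic bromination of a deactivated arene with protonated NBS, where the ortho-directing fluorine and the meta-directing formyl group both point to positions 3 and 5.

Step 6
Reactants: 8 2-(benzyloxy)-3,4,5-trimethoxyphenol; 10 3,5-dibromo-4-fluorobenzaldehyde
Product: 11 CD aldehyde 4-[2-(benzyloxy)-3,4,5-trimethoxyphenoxy]-3,5-dibromobenzaldehyde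
Conditions: K2CO3, DMF, 80 °C
Reagents that add atoms: none
Why: Nucleophilic aromatic substitution by addition–elimination: the para-formyl group and the two inductively withdrawing ortho bromines stabilise the Meisenheimer adduct and fluoride leaves, forming the ether between carbon 1 of ring D and carbon 4 of ring C.

Step 7
Reactants: 11 CD aldehyde
Product: 13 CD phenol 4-[2-(benzyloxy)-3,4,5-trimethoxyphenoxy]-3,5-dibromophenol, via CD formate 12 (not isolated)
Conditions: mCPBA, CH2Cl2, rt; aq. NaHCO3 wash; then K2CO3 (cat.), MeOH, rt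
Reagents that add atoms: mCPBA (3-chloroperoxybenzoic acid), OOC(=O)c1cccc(Cl)c1
Why: Baeyer–Villiger oxidation in which the para-aryloxy oxygen supports aryl migration, the bromines keep ring C inert to the peracid, and formate methanolysis frees the hydroxyl on carbon 1 of ring C.

Step 8
Reactants: 13 CD phenol; 10 3,5-dibromo-4-fluorobenzaldehyde
Product: 14 BCD aldehyde 3,5-dibromo-4-{3,5-dibromo-4-[2-(benzyloxy)-3,4,5-trimethoxyphenoxy]phenoxy}benzaldehyde
Conditions: K2CO3, DMF, 90 °C
Reagents that add atoms: none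
Why: Second fluoride SNAr, now with a phenoxide that has no ortho substituent, forming the ether between carbon 1 of ring C and carbon 4 of ring B; ring C has lost its formyl group and is no longer an electrophile.

Step 9
Reactants: 14 BCD aldehyde
Product: 16 BCD phenol 3,5-dibromo-4-{3,5-dibromo-4-[2-(benzyloxy)-3,4,5-trimethoxyphenoxy]phenoxy}phenol, via BCD formate 15 (not isolated)
Conditions: mCPBA, CH2Cl2, rt; aq. NaHCO3 wash; then K2CO3 (cat.), MeOH, rt
Reagents that add atoms: mCPBA (3-chloroperoxybenzoic acid), OOC(=O)c1cccc(Cl)c1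
Why: Baeyer–Villiger oxidation as in step 7, with the formyl group of ring B replaced by a hydroxyl on carbon 1 of that ring after formate methanolysis.

Step 10
Reactants: 16 BCD phenol; 10 3,5-dibromo-4-fluorobenzaldehyde
Product: 17 ABCD aldehyde 3,5-dibromo-4-(3,5-dibromo-4-{3,5-dibromo-4-[2-(benzyloxy)-3,4,5-trimethoxyphenoxy]phenoxy}phenoxy)benzaldehyde
Conditions: K2CO3, DMF, 90 °C
Reagents that add atoms: none
Why: Third fluoride SNAr under the same activation, forming the ether between carbon 1 of ring B and carbon 1 of ring A and completing the tetramer skeleton.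

Step 11
Reactants: 17 ABCD aldehyde
Product: 19 hexabromo ABCD phenol, via ABCD formate 18 (not isolated)
Conditions: mCPBA, CH2Cl2, rt; aq. NaHCO3 wash; then K2CO3 (cat.), MeOH, rt
Reagents that add atoms: mCPBA (3-chloroperoxybenzoic acid), OOC(=O)c1cccc(Cl)c1
Why: Baeyer–Villiger oxidation as in steps 7 and 9, turning the last formyl group into the oxygen on carbon 4 of ring A.

Step 12
Reactants: 19 hexabromo ABCD phenol
Product: 20 hexabromo ABCD tetramer (methyl ether on ring A, benzyl ether on ring D)
Conditions: MeI, K2CO3, acetone, reflux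
Reagents that add atoms: iodomethane, CI
Why: Williamson methylation of an unhindered, fairly acidic phenol, which removes the only acidic site before the strongly basic exchange.

Step 13
Reactants: 20 hexabromo ABCD tetramer
Product: 21 permethylated ABCD tetramer (benzyl ether on ring D)
Conditions: NaOMe (5 M in MeOH, large excess), CuBr (monovalent copper, 20 mol% per C–Br), EtOAc (cat.), DMF, 110 °C, argon
Reagents that add atoms: sodium methoxide, C[O-].[Na+]
Why: A methoxocuprate, Na[Cu(OMe)2], formed from CuBr and NaOMe adds oxidatively to a C–Br bond (monovalent to trivalent copper) and C–O reductive elimination releases the aryl methyl ether and returns monovalent copper, with the ortho aryloxy oxygen able to hold the metal near the halide. The closest known reaction is the Ullmann-type copper-catalysed methanolysis of aryl bromides, including twofold exchange at both positions ortho to an oxygen substituent as in the conversion of 3,5-dibromo-4-hydroxybenzaldehyde into syringaldehyde; here it is asked to run six times on one molecule, creating the C–O bonds at carbons 2 and 6 of ring A, carbons 3 and 5 of ring B and carbons 3 and 5 of ring C. No ring closes and no stereocentre forms. The step needs chemoselectivity, namely exchange at six C–Br bonds without hydrodebromination and without methanolysis of the diaryl ethers; the sites are fixed by where the bromines sit, and with all formyl groups gone no ether carbon is activated toward addition–elimination, while the benzyl and methyl ethers are inert to methoxide. The same bromines earlier made the three SNAr steps possible and shielded rings A to C from the peracid. Material that still shows a bromine isotope pattern should be returned to the same conditions.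

Step 14
Reactants: 21 permethylated ABCD tetramer (benzyl ether on ring D)
Product: 22 ABCD phenol (free hydroxyl on ring D)
Conditions: hydrogen (1 atm), Pd/C (10% palladium on carbon), EtOAc–MeOH, rt
Reagents that add atoms: none
Why: Catalytic hydrogenolysis of the single benzyl ether, run only after all bromine has been exchanged so that no C–Br bond can be reduced; methyl and diaryl ethers do not react.

Step 15
Reactants: 23 4-bromo-2,6-dimethoxyphenol; 24 4-fluoro-2,6-dimethoxybenzaldehyde
Product: 25 EF aldehyde 4-(4-bromo-2,6-dimethoxyphenoxy)-2,6-dimethoxybenzaldehyde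
Conditions: Cs2CO3, DMSO, 120 °C
Reagents that add atoms: none
Why: Nucleophilic aromatic substitution in which the hindered but electron-rich phenoxide attacks an unhindered carbon para to the formyl group and fluoride leaves, forming the ether between carbon 4 of ring E and carbon 1 of ring F; the C–Br bond sits on an unactivated ring and is carried through.

Step 16
Reactants: 25 EF aldehyde
Product: 27 EF phenol 4-(4-bromo-2,6-dimethoxyphenoxy)-2,6-dimethoxyphenol, via EF formate 26 (not isolated)
Conditions: mCPBA, CH2Cl2, 0 °C; aq. NaHCO3 wash; then K2CO3 (cat.), MeOH, rt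
Reagents that add atoms: mCPBA (3-chloroperoxybenzoic acid), OOC(=O)c1cccc(Cl)c1
Why: Baeyer–Villiger oxidation of a 2,4,6-trioxygenated benzaldehyde, whose aryl group migrates very readily, followed by formate methanolysis to the hydroxyl on carbon 4 of ring F.

Step 17
Reactants: 27 EF phenol; 24 4-fluoro-2,6-dimethoxybenzaldehyde
Product: 28 EFG aldehyde 4-[4-(4-bromo-2,6-dimethoxyphenoxy)-2,6-dimethoxyphenoxy]-2,6-dimethoxybenzaldehyde
Conditions: Cs2CO3, DMSO, 120 °C
Reagents that add atoms: none
Why: Repeat of the step 15 SNAr with the ring F phenoxide, forming the ether between carbon 4 of ring F and carbon 1 of ring G.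

Step 18
Reactants: 28 EFG aldehyde
Product: 30 EFG phenol 4-[4-(4-bromo-2,6-dimethoxyphenoxy)-2,6-dimethoxyphenoxy]-2,6-dimethoxyphenol, via EFG formate 29 (not isolated)
Conditions: mCPBA, CH2Cl2, 0 °C; aq. NaHCO3 wash; then K2CO3 (cat.), MeOH, rt
Reagents that add atoms: mCPBA (3-chloroperoxybenzoic acid), OOC(=O)c1cccc(Cl)c1
Why: Baeyer–Villiger oxidation as in step 16, installing the third oxygen of ring G.

Step 19
Reactants: 30 EFG phenol
Product: 31 permethylated EFG bromide 5-[4-(4-bromo-2,6-dimethoxyphenoxy)-2,6-dimethoxyphenoxy]-1,2,3-trimethoxybenzene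
Conditions: MeI, K2CO3, DMF, 40 °C
Reagents that add atoms: iodomethane, CI
Why: Williamson methylation, which caps the only phenol of the trimer so that it cannot compete as a nucleophile in the union of the two blocks.

Step 20
Reactants: 22 ABCD phenol (free hydroxyl on ring D); 31 permethylated EFG bromide
Product: 32 permethylated heptamer
Conditions: CuI (monovalent copper, 20 mol%), picolinic acid (40 mol%), K3PO4, DMSO, 100 °C, argon
Reagents that add atoms: none
Why: Ullmann-type diaryl ether synthesis under picolinate-ligated copper, conditions known to accept 2,6-disubstituted phenols; the bromine-bearing carbon of ring E has two free ortho positions, and the system holds only one phenol and one C–Br bond.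

Step 21
Reactants: 32 permethylated heptamer
Product: 33 CNP0304148.0
Conditions: BBr3 (excess), CH2Cl2, −78 °C to rt; then MeOH, then water; argon throughout
Reagents that add atoms: none
Why: Lewis-acid ether cleavage in which bromide attacks the methyl carbon of each boron-bound methoxy oxygen, while the diaryl ether links, having only sp2 carbons on oxygen, are not cleaved.

**Compound list**

1 | 2,3,4-trimethoxybenzaldehyde | COc1ccc(C=O)c(OC)c1OC | starting material
2 | 2,3,4-trimethoxyphenyl formate | COc1ccc(OC=O)c(OC)c1OC | intermediate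
3 | 2,3,4-trimethoxyphenol | COc1ccc(O)c(OC)c1OC | intermediate
4 | 2-hydroxy-3,4,5-trimethoxybenzaldehyde | COc1cc(C=O)c(O)c(OC)c1OC | intermediate
5 | benzyl bromide | BrCc1ccccc1 | starting material
6 | 2-(benzyloxy)-3,4,5-trimethoxybenzaldehyde | COc1cc(C=O)c(OCc2ccccc2)c(OC)c1OC | intermediate
7 | 2-(benzyloxy)-3,4,5-trimethoxyphenyl formate | COc1cc(OC=O)c(OCc2ccccc2)c(OC)c1OC | intermediate
8 | 2-(benzyloxy)-3,4,5-trimethoxyphenol (ring D phenol) | COc1cc(O)c(OCc2ccccc2)c(OC)c1OC | intermediate
9 | 4-fluorobenzaldehyde | O=Cc1ccc(F)cc1 | starting material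
10 | 3,5-dibromo-4-fluorobenzaldehyde | O=Cc1cc(Br)c(F)c(Br)c1 | intermediate
11 | CD aldehyde: 4-[2-(benzyloxy)-3,4,5-trimethoxyphenoxy]-3,5-dibromobenzaldehyde | O=Cc1cc(Br)c(Oc2cc(OC)c(OC)c(OC)c2OCc2ccccc2)c(Br)c1 | intermediate
12 | CD formate: 4-[2-(benzyloxy)-3,4,5-trimethoxyphenoxy]-3,5-dibromophenyl formate | O=COc1cc(Br)c(Oc2cc(OC)c(OC)c(OC)c2OCc2ccccc2)c(Br)c1 | intermediate
13 | CD phenol: 4-[2-(benzyloxy)-3,4,5-trimethoxyphenoxy]-3,5-dibromophenol | Oc1cc(Br)c(Oc2cc(OC)c(OC)c(OC)c2OCc2ccccc2)c(Br)c1 | intermediate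
14 | BCD aldehyde: 3,5-dibromo-4-{3,5-dibromo-4-[2-(benzyloxy)-3,4,5-trimethoxyphenoxy]phenoxy}benzaldehyde | O=Cc1cc(Br)c(Oc2cc(Br)c(Oc3cc(OC)c(OC)c(OC)c3OCc3ccccc3)c(Br)c2)c(Br)c1 | intermediate
15 | BCD formate: formate ester of 16 | O=COc1cc(Br)c(Oc2cc(Br)c(Oc3cc(OC)c(OC)c(OC)c3OCc3ccccc3)c(Br)c2)c(Br)c1 | intermediate
16 | BCD phenol: 3,5-dibromo-4-{3,5-dibromo-4-[2-(benzyloxy)-3,4,5-trimethoxyphenoxy]phenoxy}phenol | Oc1cc(Br)c(Oc2cc(Br)c(Oc3cc(OC)c(OC)c(OC)c3OCc3ccccc3)c(Br)c2)c(Br)c1 | intermediate
17 | ABCD aldehyde: 3,5-dibromo-4-(3,5-dibromo-4-{3,5-dibromo-4-[2-(benzyloxy)-3,4,5-trimethoxyphenoxy]phenoxy}phenoxy)benzaldehyde | O=Cc1cc(Br)c(Oc2cc(Br)c(Oc3cc(Br)c(Oc4cc(OC)c(OC)c(OC)c4OCc4ccccc4)c(Br)c3)c(Br)c2)c(Br)c1 | intermediate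
18 | ABCD formate: formate ester of 19 | O=COc1cc(Br)c(Oc2cc(Br)c(Oc3cc(Br)c(Oc4cc(OC)c(OC)c(OC)c4OCc4ccccc4)c(Br)c3)c(Br)c2)c(Br)c1 | intermediate
19 | hexabromo ABCD phenol: free hydroxyl para to the ether oxygen of ring A, rings A, B and C each 3,5-dibrominated, benzyl ether on ring D | Oc1cc(Br)c(Oc2cc(Br)c(Oc3cc(Br)c(Oc4cc(OC)c(OC)c(OC)c4OCc4ccccc4)c(Br)c3)c(Br)c2)c(Br)c1 | intermediate
20 | hexabromo ABCD tetramer (methyl ether on ring A, benzyl ether on ring D): 1-(benzyloxy)-2,3,4-trimethoxy-6-{2,6-dibromo-4-[2,6-dibromo-4-(2,6-dibromo-4-methoxyphenoxy)phenoxy]phenoxy}benzene | COc1cc(Br)c(Oc2cc(Br)c(Oc3cc(Br)c(Oc4cc(OC)c(OC)c(OC)c4OCc4ccccc4)c(Br)c3)c(Br)c2)c(Br)c1 | intermediate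
21 | permethylated ABCD tetramer (benzyl ether on ring D): 1-(benzyloxy)-2,3,4-trimethoxy-6-{2,6-dimethoxy-4-[2,6-dimethoxy-4-(2,4,6-trimethoxyphenoxy)phenoxy]phenoxy}benzene | COc1cc(OC)c(Oc2cc(OC)c(Oc3cc(OC)c(Oc4cc(OC)c(OC)c(OC)c4OCc4ccccc4)c(OC)c3)c(OC)c2)c(OC)c1 | intermediate
22 | ABCD phenol (free hydroxyl on ring D): 2,3,4-trimethoxy-6-{2,6-dimethoxy-4-[2,6-dimethoxy-4-(2,4,6-trimethoxyphenoxy)phenoxy]phenoxy}phenol | COc1cc(OC)c(Oc2cc(OC)c(Oc3cc(OC)c(Oc4cc(OC)c(OC)c(OC)c4O)c(OC)c3)c(OC)c2)c(OC)c1 | intermediate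
23 | 4-bromo-2,6-dimethoxyphenol | COc1cc(Br)cc(OC)c1O | starting material
24 | 4-fluoro-2,6-dimethoxybenzaldehyde | COc1cc(F)cc(OC)c1C=O | starting material
25 | EF aldehyde: 4-(4-bromo-2,6-dimethoxyphenoxy)-2,6-dimethoxybenzaldehyde | COc1cc(Br)cc(OC)c1Oc1cc(OC)c(C=O)c(OC)c1 | intermediate
26 | EF formate: 4-(4-bromo-2,6-dimethoxyphenoxy)-2,6-dimethoxyphenyl formate | COc1cc(Br)cc(OC)c1Oc1cc(OC)c(OC=O)c(OC)c1 | intermediate
27 | EF phenol: 4-(4-bromo-2,6-dimethoxyphenoxy)-2,6-dimethoxyphenol | COc1cc(Br)cc(OC)c1Oc1cc(OC)c(O)c(OC)c1 | intermediate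
28 | EFG aldehyde: 4-[4-(4-bromo-2,6-dimethoxyphenoxy)-2,6-dimethoxyphenoxy]-2,6-dimethoxybenzaldehyde | COc1cc(Br)cc(OC)c1Oc1cc(OC)c(Oc2cc(OC)c(C=O)c(OC)c2)c(OC)c1 | intermediate
29 | EFG formate: formate ester of 30 | COc1cc(Br)cc(OC)c1Oc1cc(OC)c(Oc2cc(OC)c(OC=O)c(OC)c2)c(OC)c1 | intermediate
30 | EFG phenol (free hydroxyl on ring G): 4-[4-(4-bromo-2,6-dimethoxyphenoxy)-2,6-dimethoxyphenoxy]-2,6-dimethoxyphenol | COc1cc(Br)cc(OC)c1Oc1cc(OC)c(Oc2cc(OC)c(O)c(OC)c2)c(OC)c1 | intermediate
31 | permethylated EFG bromide: 5-[4-(4-bromo-2,6-dimethoxyphenoxy)-2,6-dimethoxyphenoxy]-1,2,3-trimethoxybenzene | COc1cc(Br)cc(OC)c1Oc1cc(OC)c(Oc2cc(OC)c(OC)c(OC)c2)c(OC)c1 | intermediate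
32 | permethylated heptamer (heptadecamethyl ether of the target) | COc1cc(OC)c(Oc2cc(OC)c(Oc3cc(OC)c(Oc4cc(OC)c(OC)c(OC)c4Oc4cc(OC)c(Oc5cc(OC)c(Oc6cc(OC)c(OC)c(OC)c6)c(OC)c5)c(OC)c4)c(OC)c3)c(OC)c2)c(OC)c1 | intermediate
33 | CNP0304148.0 | Oc1cc(O)c(Oc2cc(O)c(Oc3cc(O)c(Oc4cc(O)c(O)c(O)c4Oc4cc(O)c(Oc5cc(O)c(Oc6cc(O)c(O)c(O)c6)c(O)c5)c(O)c4)c(O)c3)c(O)c2)c(O)c1 | target

**Step count and risks**

Total steps: 21. Longest linear sequence: 15 steps (steps 1–4, 6–14, 20, 21, from 2,3,4-trimethoxybenzaldehyde); the EFG branch contributes steps 15–19 and step 5 supplies the dibromo fluoroarene.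

Most likely to fail:

1. Step 13. The exchange may stall after only some of the six sites have reacted, and protonation of aryl–copper intermediates may replace bromine by hydrogen, leaving close-running mixtures of partly methoxylated and partly reduced tetramers. The fallback spreads the exchange over the assembly so that only the twofold exchange is ever asked for. It sets out from 13 and returns at 21. Compound 13 is treated with NaOMe and CuBr in DMF–MeOH to give 4-[2-(benzyloxy)-3,4,5-trimethoxyphenoxy]-3,5-dimethoxyphenol F1. SNAr of F1 with 10 (K2CO3, DMF) gives the BCD aldehyde with dibromo ring B and dimethoxy ring C F2. Baeyer–Villiger oxidation with mCPBA at 0 °C gives the BCD formate with dibromo ring B and dimethoxy ring C F3, which is methanolysed to the BCD phenol with dibromo ring B and dimethoxy ring C F4. A second twofold exchange gives the BCD phenol with dimethoxy rings B and C F5. SNAr with 10 gives the ABCD aldehyde with dibromo ring A and dimethoxy rings B and C F6. Oxidation gives the ABCD formate with dibromo ring A and dimethoxy rings B and C F7, and methanolysis the ABCD phenol with dibromo ring A and dimethoxy rings B and C F8. Methylation with MeI and K2CO3 gives the ABCD methyl ether with dibromo ring A and dimethoxy rings B and C F9, and a last twofold exchange converts F9 into 21.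

2. Step 20. The ring D phenoxide, flanked by an aryloxy and a methoxy group, may bind copper poorly and the electron-rich bromide may add slowly, so that reduction of the C–Br bond or simple non-conversion outruns C–O bond formation. The fallback switches to oxidative copper coupling of a boronic acid, a reaction known to accept phenols with two ortho substituents. It sets out from 31 and returns at 32. Bromine–lithium exchange on 31 (n-BuLi, THF, −78 °C, B(OiPr)3 present for in situ trapping, then aqueous acid) gives the EFG boronic acid F10. Chan–Lam–Evans coupling of F10 with 22 (Cu(OAc)2, divalent copper, pyridine, Et3N, 4 Å molecular sieves, CH2Cl2, air, rt) gives 32.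

3. Step 15 (repeated in step 17). The two methoxy groups beside the formyl group weaken its activation of the para fluoride and the phenoxide is hindered, so the substitution may stall, and forcing it may cause demethylation by the phenoxide. The fallback builds the EFG bromide by iodide-selective copper couplings from the ring G end. It sets out from 23 and returns at 31. Coupling of 23 with commercial 5-iodo-1,2,3-trimethoxybenzene (CuI, picolinic acid, K3PO4, DMSO, 80 °C, the C–I bond reacting before the C–Br bond of the electron-rich bromophenoxide) gives the GF bromide 5-(4-bromo-2,6-dimethoxyphenoxy)-1,2,3-trimethoxybenzene F11. Aromatic Finkelstein exchange (CuI, NaI, trans-N,N′-dimethylcyclohexane-1,2-diamine, dioxane, 110 °C) gives the GF iodide 5-(4-iodo-2,6-dimethoxyphenoxy)-1,2,3-trimethoxybenzene F12. A second iodide-selective coupling of F12 with 23 under the first conditions gives 31.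

**Further compounds**

F1 | step 13 | 4-[2-(benzyloxy)-3,4,5-trimethoxyphenoxy]-3,5-dimethoxyphenol | Oc1cc(OC)c(Oc2cc(OC)c(OC)c(OC)c2OCc2ccccc2)c(OC)c1
F2 | step 13 | BCD aldehyde with dibromo ring B and dimethoxy ring C | O=Cc1cc(Br)c(Oc2cc(OC)c(Oc3cc(OC)c(OC)c(OC)c3OCc3ccccc3)c(OC)c2)c(Br)c1
F3 | step 13 | BCD formate with dibromo ring B and dimethoxy ring C | O=COc1cc(Br)c(Oc2cc(OC)c(Oc3cc(OC)c(OC)c(OC)c3OCc3ccccc3)c(OC)c2)c(Br)c1
F4 | step 13 | BCD phenol with dibromo ring B and dimethoxy ring C | Oc1cc(Br)c(Oc2cc(OC)c(Oc3cc(OC)c(OC)c(OC)c3OCc3ccccc3)c(OC)c2)c(Br)c1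
F5 | step 13 | BCD phenol with dimethoxy rings B and C | Oc1cc(OC)c(Oc2cc(OC)c(Oc3cc(OC)c(OC)c(OC)c3OCc3ccccc3)c(OC)c2)c(OC)c1
F6 | step 13 | ABCD aldehyde with dibromo ring A and dimethoxy rings B and C | O=Cc1cc(Br)c(Oc2cc(OC)c(Oc3cc(OC)c(Oc4cc(OC)c(OC)c(OC)c4OCc4ccccc4)c(OC)c3)c(OC)c2)c(Br)c1
F7 | step 13 | ABCD formate with dibromo ring A and dimethoxy rings B and C | O=COc1cc(Br)c(Oc2cc(OC)c(Oc3cc(OC)c(Oc4cc(OC)c(OC)c(OC)c4OCc4ccccc4)c(OC)c3)c(OC)c2)c(Br)c1
F8 | step 13 | ABCD phenol with dibromo ring A and dimethoxy rings B and C | Oc1cc(Br)c(Oc2cc(OC)c(Oc3cc(OC)c(Oc4cc(OC)c(OC)c(OC)c4OCc4ccccc4)c(OC)c3)c(OC)c2)c(Br)c1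
F9 | step 13 | ABCD methyl ether with dibromo ring A and dimethoxy rings B and C | COc1cc(Br)c(Oc2cc(OC)c(Oc3cc(OC)c(Oc4cc(OC)c(OC)c(OC)c4OCc4ccccc4)c(OC)c3)c(OC)c2)c(Br)c1
F10 | step 20 | EFG boronic acid | OB(O)c1cc(OC)c(Oc2cc(OC)c(Oc3cc(OC)c(OC)c(OC)c3)c(OC)c2)c(OC)c1
F11 | step 15 | GF bromide 5-(4-bromo-2,6-dimethoxyphenoxy)-1,2,3-trimethoxybenzene | COc1cc(Br)cc(OC)c1Oc1cc(OC)c(OC)c(OC)c1
F12 | step 15 | GF iodide 5-(4-iodo-2,6-dimethoxyphenoxy)-1,2,3-trimethoxybenzene | COc1cc(I)cc(OC)c1Oc1cc(OC)c(OC)c(OC)c1
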